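In a one-step world with a catalyst that lasts, the rate follows substrate, r = Vmax·S/(Km + S), where S is the substrate present, Vmax the rate at saturation and Km the half-saturation concentration. The integrated rate law then says that Q = ln(Si/S) + (Si − S)/Km, with Si the charge, grows in step with time.

| setting | Saturday's | Sunday's | Tuesday's | Monday's |
|---|---|---|---|---|
| substrate | 250 mM | 750 mM | 250 mM | 100 mM |
| free catalyst | 13.0 mM | 13.0 mM | 13.0 mM | 13.0 mM |
| product |  |  | 120 mM |  |
| time |  |  |  | 43 min |

| run | time / min | [product] / mM |
|---|---|---|
| Saturday's run | 7.2 | 78 |
| Saturday's run | 14 | 137 |
| Saturday's run | 22 | 187 |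
| Saturday's run | 29 | 192 |
| Saturday's run | 36 | 203 |
| Saturday's run | 43 | 208 |
| Sunday's run | 7.2 | 107 |
| Sunday's run | 14 | 194 |
| Sunday's run | 22 | 284 |
| Sunday's run | 29 | 345 |
| Sunday's run | 36 | 396 |
| Sunday's run | 43 | 415 |
| Tuesday's run | 7.2 | 201 |
| Tuesday's run | 14 | 245 |
| Tuesday's run | 22 | 275 |
| Tuesday's run | 29 | 290 |
| Tuesday's run | 36 | 301 |
| Tuesday's run | 43 | 298 |

(scatter of a reading: 4 mM)

* apparent order in [substrate] of the starting rate, round the charge of the Saturday's run (the rate where two percent of its substrate have turned into product) (one fixed amount of product, the same in the runs compared)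
* product in the Monday's run at 43 min, as a share of the substrate charged

The first readings of Saturday's and Sunday's runs, taken at their mean substrate, give me a rough Km of 134 mM, and so an order Km/(Km + Si) of 0.349 round Saturday's charge.

But Sunday's mean rate sinks from 14.9 mM/min over the first reading to 5.00 mM/min over the last two intervals, with a reading of 335 mM of substrate still present at 43 min, more than Km. I read that as a fading catalyst and replace its activity, the working share of the catalyst charged, by its mean: Q then equals Vmax/Km times mean activity times time. Saturday's last reading gives 3.33, and this is the catalyst's delivered work.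

I give Monday's flask the same work in the same time. By my estimate that leaves 7.11 mM of substrate in Monday's run at 43 min, so 92.9% is product.

The forecast gives 0.32 and 82.5%, both different from my figures, and says of Monday's run: “it should be essentially at equilibrium”.

The flask gives an order of 0.28 round Saturday's charge and 96.1% in Monday's run.

    free catalyst + substrate → product + free catalyst (14.22 /M/min)
    free catalyst + substrate ⇌ idle catalyst-substrate complex, settled at all times (11.60 /M)
    free catalyst + product → spent catalyst + product (0.6240 /M/min)

Here product takes free catalyst to spent catalyst. Monday's Q comes to 3.97, more than Saturday's 3.33. Saturday's and Tuesday's runs both make new product equal to half their substrate charge, the same Q of 1.62, in 12.5 min and 14.9 min, so Tuesday's mean activity up to there is 0.839 of Saturday's.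

(The runs are calculated on assumed constants; scatter was added.)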